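**Retrosynthetic overview**
1. The last C–C bond is C6–C1''. It comes from a Heck reaction of 6-iodoflavanone 12 with (S)-β-citronellene 13, which supplies C3'' from the chiral pool. The iodine is placed ortho to the chelated 5-OH, and all silyl ethers are removed at the end with buffered fluoride.
2. The core disconnection makes the C2–C1' aryl bond and ring C (O1, C2, C3, C4, C4a, C8a) together from racemic cyclopropanol 5. In 5 the oxygen ring (O1, C2, C4, C4a, C8a) is still five-membered, and C3 sits outside it as the cyclopropane CH2.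
3. The enabling feature is that C2 of ring C is both α to the ring oxygen O1 and β to the C4 carbonyl. β-Scission of the cyclopropyloxy radical at C4 therefore breaks the C2–C4 zero bridge, takes C3 into the ring and leaves a stabilised prochiral radical on C2. A chiral aryl nickel complex made from 7 turns this radical into the 2S centre.
4. Compound 5 comes in three steps from 4,6-dihydroxybenzofuran-3(2H)-one 1: silylation, silyl enol ether formation, and Simmons–Smith reaction.
5. Ring order: rings A and B and the furanone ring are bought. The cyclopropane is made in step 3. Ring C is made in step 5 by merging the three- and the five-membered ring.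

Key step: step 5

Assumption: 1, 6 and 13 are taken as catalogue chemicals, and of the two antipodes of the bioxazoline ligand the one that leads to 2S is used. Racemates are written without stereo marks; primes denote ring B and double primes the side chain.

Step 1
Reactants: 1 4,6-dihydroxybenzofuran-3(2H)-one
Product: 2 4,6-bis(tert-butyldimethylsilyloxy)benzofuran-3(2H)-one
Conditions: TBSCl (2.4 equiv), imidazole (5 equiv), DMF, 0 °C to rt
Reagents that add atoms: tert-butyldimethylsilyl chloride, CC(C)(C)[Si](C)(C)Cl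
Why: Standard imidazole-promoted O-silylation of phenols, which also takes the only weakly chelated 4-OH of the five-membered ketone; silyl ethers are chosen because they can be removed at the end without acid, base or hydrogen.

Step 2
Reactants: 2 4,6-bis(tert-butyldimethylsilyloxy)benzofuran-3(2H)-one
Product: 3 4,6-bis(tert-butyldimethylsilyloxy)-3-(trimethylsilyloxy)benzofuran
Conditions: TMSOTf (1.3 equiv), Et3N (2 equiv), CH2Cl2, 0 °C; pentane, filtration
Reagents that add atoms: trimethylsilyl trifluoromethanesulfonate, C[Si](C)(C)OS(=O)(=O)C(F)(F)F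
Why: Soft enolisation and O-silylation of a ketone that has α-hydrogens only at C2 and whose enol form is an aromatic benzofuran, so that a single silyl enol ether should form easily.

Step 3
Reactants: 3 4,6-bis(tert-butyldimethylsilyloxy)-3-(trimethylsilyloxy)benzofuran
Product: 5 rac-4,6-bis(tert-butyldimethylsilyloxy)-1a,6b-dihydro-1H-cyclopropa[b][1]benzofuran-6b-ol (cis-fused), via trimethylsilyl cyclopropyl ether 4 (not isolated)
Conditions: Et2Zn (3 equiv), CH2I2 (3 equiv), CH2Cl2, 0 °C to rt; aq NH4Cl; then citric acid (cat.), MeOH, 0 °C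
Reagents that add atoms: diiodomethane, ICI
Why: Furukawa variant of the Simmons–Smith cyclopropanation of a silyl enol ether: the C2=C3 bond carries two oxygen donors and is the only non-benzenoid π bond, the cis ring fusion is the only possible one so that 5 is a single racemic diastereomer, and the alkyl O–SiMe3 bond is methanolysed under mild acid that leaves the aryl O–SiMe2tBu bonds.

Step 4
Reactants: 6 4-bromocatechol (4-bromobenzene-1,2-diol)
Product: 7 4-bromo-1,2-bis(tert-butyldimethylsilyloxy)benzene
Conditions: TBSCl (2.4 equiv), imidazole (5 equiv), DMF, rt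
Reagents that add atoms: tert-butyldimethylsilyl chloride, CC(C)(C)[Si](C)(C)Cl
Why: Standard imidazole-promoted silylation of both catechol hydroxyls.

Step 5
Reactants: 5 rac-4,6-bis(tert-butyldimethylsilyloxy)-1a,6b-dihydro-1H-cyclopropa[b][1]benzofuran-6b-ol; 7 4-bromo-1,2-bis(tert-butyldimethylsilyloxy)benzene
Product: 9 (2S)-5,7,3',4'-tetrakis(tert-butyldimethylsilyloxy)flavanone, via 4-oxochroman-2-yl radical 8 (not isolated)
Conditions: [Ir(dF(CF3)ppy)2(dtbbpy)]PF6 (2 mol %), NiBr2(dme) (10 mol %), C2-symmetric 4,4'-dibenzyl-4,4',5,5'-tetrahydro-2,2'-bioxazole (12 mol %, as whichever enantiomer delivers 9), 2,4,6-collidine (1.5 equiv), 7 (1.5 equiv), DMA, 450 nm LED, 15 °C, argon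
Reagents that add atoms: none
Why: Proposed new method: the excited iridium photocatalyst and collidine take one electron and the proton from the electron-rich 1-arylcyclopropanol 5, and the cyclopropyloxy radical undergoes β-scission of the zero-bridge bond C1a–C6b (the future C2 and C4), which releases the cyclopropane strain, turns C6b into the C4 ketone and leaves the radical next to O1 (radical 8). No ring is closed by cyclisation: the six-membered ring C arises by merging the three- and the five-membered ring of the 2-oxabicyclo[3.1.0]hexane unit, which is a one-carbon enlargement of the furanone ring in the Dowd–Beckwith sense. Radical 8 is captured by the aryl nickel bromide formed from zerovalent nickel and 7, reductive elimination from trivalent nickel makes the C2–C1' bond, and the reduced photocatalyst returns monovalent nickel to zerovalent nickel, so the step is redox-neutral. The closest known reaction types are the nickel/photoredox ring-opening arylation of cyclopropanols and other tertiary cycloalkanols with aryl bromides, the FeCl3-induced ring enlargement of 1-oxybicyclo[n.1.0]alkanes and the enantioselective nickel/photochemical arylation of α-oxy radicals of cyclic ethers; their combination, a benzofuranone-derived cyclopropanol and an enantioconvergent outcome have not been shown. The only new stereocentre, C2, is controlled by the chiral bioxazoline on nickel, and both enantiomers of racemic 5 converge on the planar radical 8. The step needs endocyclic instead of exocyclic bond cleavage, which is secured because the endocyclic path gives a secondary α-aryloxy radical, the other path gives only a primary one and both equilibrate through the cyclopropyloxy radical, and it needs coupling to outrun β-hydride loss to the chromone, which the rigid bidentate nitrogen ligand favours.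

Step 6
Reactants: 9 (2S)-5,7,3',4'-tetrakis(tert-butyldimethylsilyloxy)flavanone
Product: 11 (2S)-5-hydroxy-7,3',4'-tris(tert-butyldimethylsilyloxy)flavanone, via dichloroboryl chelate 10 (not isolated)
Conditions: BCl3 (1.05 equiv), CH2Cl2, −78 °C; then H2O, −78 °C to 0 °C
Reagents that add atoms: boron trichloride, ClB(Cl)Cl (its atoms stay only in intermediate 10)
Why: Chelation-controlled ether cleavage known from the selective 5-O-dealkylation of flavonoids: BCl3 binds to the C4 carbonyl oxygen, only the peri 5-O–Si bond lies within reach for chloride-assisted transfer to boron, and the low temperature keeps the C2–O1 bond and with it the stereocentre untouched.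

Step 7
Reactants: 11 (2S)-5-hydroxy-7,3',4'-tris(tert-butyldimethylsilyloxy)flavanone
Product: 12 (2S)-5-hydroxy-6-iodo-7,3',4'-tris(tert-butyldimethylsilyloxy)flavanone
Conditions: NIS (1.05 equiv), DMF, 0 °C, dark
Reagents that add atoms: N-iodosuccinimide, O=C1CCC(=O)N1I
Why: Electrophilic aromatic iodination with NIS under neutral conditions, which in 5-hydroxy-7-alkoxy flavonoids is directed ortho to the chelated 5-OH to C6, while ring B without a free phenol and the α-carbon C3 are less reactive.

Step 8
Reactants: 12 (2S)-5-hydroxy-6-iodo-7,3',4'-tris(tert-butyldimethylsilyloxy)flavanone; 13 (S)-β-citronellene, (3S)-3,7-dimethylocta-1,6-diene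
Product: 14 (2S)-6-[(1E,3S)-3,7-dimethylocta-1,6-dienyl]-5-hydroxy-7,3',4'-tris(tert-butyldimethylsilyloxy)flavanone
Conditions: Pd2(dba)3 (3 mol %), [HP(t-Bu)3]BF4 (12 mol %), Cy2NMe (1.6 equiv), 13 (3 equiv), 1,4-dioxane, 50 °C
Reagents that add atoms: none
Why: Mizoroki–Heck reaction: the aryl palladium iodide adds to the terminal carbon of the monosubstituted alkene of 13, syn β-hydride elimination of the benzylic hydrogen gives the conjugated E alkene, the trisubstituted alkene is inert, C3'' comes unchanged from 13, and the hindered amine strips HI from the palladium hydride fast enough to suppress double bond migration while being too weak to open ring C.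

Step 9
Reactants: 14 (2S)-6-[(1E,3S)-3,7-dimethylocta-1,6-dienyl]-5-hydroxy-7,3',4'-tris(tert-butyldimethylsilyloxy)flavanone
Product: 15 (2S)-6-[(1E,3S)-3,7-dimethylocta-1,6-dienyl]-5,7,3',4'-tetrahydroxyflavanone (CNP0230070.1)
Conditions: Et3N·3HF (1.5 equiv), THF, 0 °C to rt, argon
Reagents that add atoms: none
Why: Fluoride-driven cleavage of aryl silyl ethers in a slightly acidic buffered medium, in which no phenoxide builds up, so that neither retro-oxa-Michael opening of ring C nor quinone methide formation from the 4'-OH should racemise C2, and the electron-rich styrene is not protonated.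

**Compound list**
1 | 4,6-dihydroxybenzofuran-3(2H)-one | O=C1COc2cc(O)cc(O)c12 | starting material
2 | 4,6-bis(tert-butyldimethylsilyloxy)benzofuran-3(2H)-one | O=C1COc2cc(O[Si](C)(C)C(C)(C)C)cc(O[Si](C)(C)C(C)(C)C)c12 | intermediate
3 | 4,6-bis(tert-butyldimethylsilyloxy)-3-(trimethylsilyloxy)benzofuran | C[Si](C)(C)Oc1coc2cc(O[Si](C)(C)C(C)(C)C)cc(O[Si](C)(C)C(C)(C)C)c12 | intermediate
4 | rac-4,6-bis(tert-butyldimethylsilyloxy)-6b-(trimethylsilyloxy)-1a,6b-dihydro-1H-cyclopropa[b][1]benzofuran (not isolated) | C[Si](C)(C)OC12CC1Oc1cc(O[Si](C)(C)C(C)(C)C)cc(O[Si](C)(C)C(C)(C)C)c12 | intermediate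
5 | rac-4,6-bis(tert-butyldimethylsilyloxy)-1a,6b-dihydro-1H-cyclopropa[b][1]benzofuran-6b-ol | OC12CC1Oc1cc(O[Si](C)(C)C(C)(C)C)cc(O[Si](C)(C)C(C)(C)C)c12 | intermediate
6 | 4-bromocatechol | Oc1ccc(Br)cc1O | starting material
7 | 4-bromo-1,2-bis(tert-butyldimethylsilyloxy)benzene | CC(C)(C)[Si](C)(C)Oc1ccc(Br)cc1O[Si](C)(C)C(C)(C)C | intermediate
8 | 5,7-bis(tert-butyldimethylsilyloxy)-4-oxochroman-2-yl radical (not isolated) | O=C1C[CH]Oc2cc(O[Si](C)(C)C(C)(C)C)cc(O[Si](C)(C)C(C)(C)C)c12 | intermediate
9 | (2S)-5,7,3',4'-tetrakis(tert-butyldimethylsilyloxy)flavanone | O=C1C[C@@H](c2ccc(O[Si](C)(C)C(C)(C)C)c(O[Si](C)(C)C(C)(C)C)c2)Oc2cc(O[Si](C)(C)C(C)(C)C)cc(O[Si](C)(C)C(C)(C)C)c12 | intermediate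
10 | (2S)-5-(dichloroboryloxy)-7,3',4'-tris(tert-butyldimethylsilyloxy)flavanone, chelated to the C4 carbonyl (not isolated) | ClB(Cl)Oc1cc(O[Si](C)(C)C(C)(C)C)cc2c1C(=O)C[C@@H](c1ccc(O[Si](C)(C)C(C)(C)C)c(O[Si](C)(C)C(C)(C)C)c1)O2 | intermediate
11 | (2S)-5-hydroxy-7,3',4'-tris(tert-butyldimethylsilyloxy)flavanone | Oc1cc(O[Si](C)(C)C(C)(C)C)cc2c1C(=O)C[C@@H](c1ccc(O[Si](C)(C)C(C)(C)C)c(O[Si](C)(C)C(C)(C)C)c1)O2 | intermediate
12 | (2S)-5-hydroxy-6-iodo-7,3',4'-tris(tert-butyldimethylsilyloxy)flavanone | Oc1c(I)c(O[Si](C)(C)C(C)(C)C)cc2c1C(=O)C[C@@H](c1ccc(O[Si](C)(C)C(C)(C)C)c(O[Si](C)(C)C(C)(C)C)c1)O2 | intermediate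
13 | (S)-β-citronellene, (3S)-3,7-dimethylocta-1,6-diene | CC(C)=CCC[C@H](C)C=C | starting material
14 | (2S)-6-[(1E,3S)-3,7-dimethylocta-1,6-dienyl]-5-hydroxy-7,3',4'-tris(tert-butyldimethylsilyloxy)flavanone | CC(C)=CCC[C@H](C)/C=C/c1c(O[Si](C)(C)C(C)(C)C)cc2c(c1O)C(=O)C[C@@H](c1ccc(O[Si](C)(C)C(C)(C)C)c(O[Si](C)(C)C(C)(C)C)c1)O2 | intermediate
15 | (2S)-6-[(1E,3S)-3,7-dimethylocta-1,6-dienyl]-5,7,3',4'-tetrahydroxyflavanone | CC(C)=CCC[C@H](C)/C=C/c1c(O)cc2c(c1O)C(=O)C[C@@H](c1ccc(O)c(O)c1)O2 | target

Total step count: 9. Longest linear sequence: 8 steps (1, 2, 3, 5, 6, 7, 8, 9).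

**Steps most likely to fail**

**Step 5.**
- What may go wrong: capture of the ring-enlarged radical by nickel may lose against β-hydride loss or hydrogen abstraction. Facial selectivity in the bond-forming reductive elimination may also be poor.
- Idea of the fallback: it keeps the ring enlargement and moves arylation and stereocontrol into a separate polar step of known type. It sets out from 5 and 7 and comes back at 9.
- Oxidation of 5 with FeCl3 (2.2 equiv) in DMF at 0 °C should break the same zero-bridge bond and give rac-2-chloro-5,7-bis(tert-butyldimethylsilyloxy)chroman-4-one F1. Et3N in CH2Cl2 then removes HCl to give 5,7-bis(tert-butyldimethylsilyloxy)-4H-chromen-4-one F2.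
- Bromide 7 is converted with n-BuLi in THF at −78 °C into 3,4-bis(tert-butyldimethylsilyloxy)phenyllithium F3. Treatment with B(OiPr)3 and then aqueous NH4Cl gives 3,4-bis(tert-butyldimethylsilyloxy)phenylboronic acid F4.
- A Hayashi–Miyaura asymmetric 1,4-addition of F4 to F2 gives 9. It uses [Rh(OH)(cod)]2 and the suitable antipode of 2,2'-bis[bis(3,4,5-trifluorophenyl)phosphino]-6,6'-dimethoxy-1,1'-biphenyl in toluene–water at rt.

**Step 8.**
- What may go wrong: β-hydride elimination toward C3'', or re-addition of palladium hydride, may move the double bond and erode C3''. The doubly ortho-substituted aryl palladium species may also insert slowly.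
- Idea of the fallback: it fixes the alkene geometry on the small fragment before the coupling and replaces carbopalladation by transmetalation. It sets out from 13 and 12 and comes back at 14.
- A boryl-Heck reaction of 13 should give 2-[(1E,3S)-3,7-dimethylocta-1,6-dienyl]-1,3,2-benzodioxaborole F5. The conditions are B-chlorocatecholborane, Pd2(dba)3, the bulky phosphine (3,5-tBu2C6H3)2P(t-Bu), Cy2NMe, PhCF3, 70 °C.
- Pinacol then converts it into 2-[(1E,3S)-3,7-dimethylocta-1,6-dienyl]-4,4,5,5-tetramethyl-1,3,2-dioxaborolane F6. Isomers can be removed at this stage.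
- Suzuki–Miyaura coupling of F6 with 12 (PdCl2(dppf), K3PO4, THF–water, 40 °C) gives 14.

**Step 7.**
- What may go wrong: site selectivity between C6 and C8 may be poor.
- Idea of the fallback: it closes C8 with a temporary bromine while C6 is still shielded by two bulky silyl ethers. It sets out from 9 and comes back at 14.
- NBS in CH2Cl2 at 0 °C should attack the only accessible ring A position of 9 and give (2S)-8-bromo-5,7,3',4'-tetrakis(tert-butyldimethylsilyloxy)flavanone F7.
- BCl3 as in step 6 gives the (2S)-8-bromo-5-(dichloroboryloxy) chelate F8. Water then gives (2S)-8-bromo-5-hydroxy-7,3',4'-tris(tert-butyldimethylsilyloxy)flavanone F9.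
- NIS can now iodinate only C6 and gives (2S)-8-bromo-5-hydroxy-6-iodo-7,3',4'-tris(tert-butyldimethylsilyloxy)flavanone F10.
- A Heck reaction with 13 under a catalyst that leaves aryl bromides untouched (Pd(OAc)2, P(o-tol)3, Cy2NMe, dioxane, 60 °C) gives (2S)-8-bromo-6-[(1E,3S)-3,7-dimethylocta-1,6-dienyl]-5-hydroxy-7,3',4'-tris(tert-butyldimethylsilyloxy)flavanone F11.
- Palladium-catalysed hydrodebromination (Pd(PPh3)4, Bu3SnH, toluene, 80 °C) gives 14.

**Further compounds**
F1 | step 5 | rac-2-chloro-5,7-bis(tert-butyldimethylsilyloxy)chroman-4-one | O=C1CC(Cl)Oc2cc(O[Si](C)(C)C(C)(C)C)cc(O[Si](C)(C)C(C)(C)C)c12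
F2 | step 5 | 5,7-bis(tert-butyldimethylsilyloxy)-4H-chromen-4-one | O=c1ccoc2cc(O[Si](C)(C)C(C)(C)C)cc(O[Si](C)(C)C(C)(C)C)c12
F3 | step 5 | 3,4-bis(tert-butyldimethylsilyloxy)phenyllithium | [Li]c1ccc(O[Si](C)(C)C(C)(C)C)c(O[Si](C)(C)C(C)(C)C)c1
F4 | step 5 | 3,4-bis(tert-butyldimethylsilyloxy)phenylboronic acid | OB(O)c1ccc(O[Si](C)(C)C(C)(C)C)c(O[Si](C)(C)C(C)(C)C)c1
F5 | step 8 | 2-[(1E,3S)-3,7-dimethylocta-1,6-dienyl]-1,3,2-benzodioxaborole | CC(C)=CCC[C@H](C)/C=C/B1Oc2ccccc2O1
F6 | step 8 | 2-[(1E,3S)-3,7-dimethylocta-1,6-dienyl]-4,4,5,5-tetramethyl-1,3,2-dioxaborolane | CC(C)=CCC[C@H](C)/C=C/B1OC(C)(C)C(C)(C)O1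
F7 | step 7 | (2S)-8-bromo-5,7,3',4'-tetrakis(tert-butyldimethylsilyloxy)flavanone | O=C1C[C@@H](c2ccc(O[Si](C)(C)C(C)(C)C)c(O[Si](C)(C)C(C)(C)C)c2)Oc2c(Br)c(O[Si](C)(C)C(C)(C)C)cc(O[Si](C)(C)C(C)(C)C)c12
F8 | step 7 | (2S)-8-bromo-5-(dichloroboryloxy)-7,3',4'-tris(tert-butyldimethylsilyloxy)flavanone | ClB(Cl)Oc1cc(O[Si](C)(C)C(C)(C)C)c(Br)c2c1C(=O)C[C@@H](c1ccc(O[Si](C)(C)C(C)(C)C)c(O[Si](C)(C)C(C)(C)C)c1)O2
F9 | step 7 | (2S)-8-bromo-5-hydroxy-7,3',4'-tris(tert-butyldimethylsilyloxy)flavanone | Oc1cc(O[Si](C)(C)C(C)(C)C)c(Br)c2c1C(=O)C[C@@H](c1ccc(O[Si](C)(C)C(C)(C)C)c(O[Si](C)(C)C(C)(C)C)c1)O2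
F10 | step 7 | (2S)-8-bromo-5-hydroxy-6-iodo-7,3',4'-tris(tert-butyldimethylsilyloxy)flavanone | Oc1c(I)c(O[Si](C)(C)C(C)(C)C)c(Br)c2c1C(=O)C[C@@H](c1ccc(O[Si](C)(C)C(C)(C)C)c(O[Si](C)(C)C(C)(C)C)c1)O2
F11 | step 7 | (2S)-8-bromo-6-[(1E,3S)-3,7-dimethylocta-1,6-dienyl]-5-hydroxy-7,3',4'-tris(tert-butyldimethylsilyloxy)flavanone | CC(C)=CCC[C@H](C)/C=C/c1c(O[Si](C)(C)C(C)(C)C)c(Br)c2c(c1O)C(=O)C[C@@H](c1ccc(O[Si](C)(C)C(C)(C)C)c(O[Si](C)(C)C(C)(C)C)c1)O2
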